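**Assumptions:** the target (C19H16O10) has no stereocentres and is achiral, so "single enantiomer" needs no stereocontrol. LiHMDS and LDA are used as commercial solutions; orsellinic acid is bought.

## Retrosynthetic overview

1. 18 ⇐ 17 by one hydrogenolysis of both benzyl groups; 17 ⇐ 15 by a single twofold ortho-formylation that installs both CHO groups at once.
2. The obvious esterification of 4-O-methylhaematommic acid with a B-ring phenol is not used. The depside C–O bond is made before ring A exists: acylketene 12 (from diketo-dioxinone 7) acylates the 5-OH of hydroquinone 11, and ring A is then closed on the ester by aldol aromatisation.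
3. Ring B is carried in as the aromatic ring of orsellinic acid 8: double benzylation, then para-oxidation/reduction gives 11. Ring A is the only ring built in the route.
4. 7 ⇐ 2,2,6-trimethyl-1,3-dioxin-4-one 1 by two successive C-acetylations.

## Route

Step 1
Reactants: 1 2,2,6-trimethyl-4H-1,3-dioxin-4-one; 2 acetyl chloride
Product: 4 2,2-dimethyl-6-(2-oxopropyl)-4H-1,3-dioxin-4-one, via lithium dienolate 3 (not isolated)
Conditions: 1 (2 equiv), LiHMDS (2 equiv), THF, −78 °C; then 2 (1 equiv), −78 °C; aq NH4Cl
Reagents that add atoms: none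
Why: Vinylogous (γ) deprotonation of the dioxinone and C-acylation of the dienolate at its terminal carbon (Claisen-type acylation), the second equivalent of dienolate absorbing the acidic product proton; no stereocentre is formed.

Step 2
Reactants: 4 2,2-dimethyl-6-(2-oxopropyl)-4H-1,3-dioxin-4-one; 5 N-methoxy-N-methylacetamide
Product: 7 6-(2,4-dioxopentyl)-2,2-dimethyl-4H-1,3-dioxin-4-one, via dilithium dianion 6 (not isolated)
Conditions: LDA (2.1 equiv), THF, −78 °C; then 5, −78 → −20 °C; 1 M HCl
Reagents that add atoms: none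
Why: Dianion Claisen condensation in which the last-formed, most nucleophilic terminal carbanion is acylated by the Weinreb amide, whose chelated tetrahedral adduct prevents over-addition; no stereocentre is formed.

Step 3
Reactants: 8 orsellinic acid (2,4-dihydroxy-6-methylbenzoic acid)
Product: 9 benzyl 4-(benzyloxy)-2-hydroxy-6-methylbenzoate
Conditions: BnBr (2.1 equiv), K2CO3 (2.5 equiv), DMF, 0 °C → rt
Reagents that add atoms: benzyl bromide BrCc1ccccc1
Why: Carboxylate O-alkylation and Williamson etherification of the 4-OH in one pot at room temperature (no decarboxylation), while the 2-OH stays free because it is locked in a hydrogen bond to the ester carbonyl and is far less nucleophilic.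

Step 4
Reactants: 9 benzyl 4-(benzyloxy)-2-hydroxy-6-methylbenzoate
Product: 11 benzyl 4-(benzyloxy)-2,5-dihydroxy-6-methylbenzoate, via quinone 10 (not isolated)
Conditions: PhI(OCOCF3)2 (2.2 equiv), MeCN/H2O 3:1, 0 °C; then aq Na2S2O4, EtOAc, rt
Reagents that add atoms: water O
Why: Hypervalent-iodine oxidative dearomatisation of the phenol with water attacking the free para position (C5) gives the p-benzoquinone, and dithionite reduction returns the hydroquinone with the new 5-OH para to the chelated 2-OH.

Step 5
Reactants: 11 benzyl 4-(benzyloxy)-2,5-dihydroxy-6-methylbenzoate; 7 6-(2,4-dioxopentyl)-2,2-dimethyl-4H-1,3-dioxin-4-one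
Product: 14 benzyl 4-(benzyloxy)-5-[(2,4-dihydroxy-6-methylbenzoyl)oxy]-2-hydroxy-6-methylbenzoate, via acylketene 12 (not isolated), via aryl trioxooctanoate 13 (not isolated)
Conditions: 7 (1.5 equiv, slow addition), PhMe, 110 °C, Ar; then Et3N (cat.), CH2Cl2, 0 °C → rt; then TFA, rt
Reagents that add atoms: none
Why: Proposed new method: thermolysis of 7 (retro-hetero-Diels–Alder, loss of acetone) gives the small, linear acylketene 12, which is captured by the only non-chelated phenol of 11 (5-OH; the 2-OH is hydrogen-bonded to the ester) to give aryl triketo ester 13, whose C2 enolate closes onto the C7 ketone and dehydrates to the resorcylate, so ring A is assembled on the hindered phenol instead of forcing a 2,6-disubstituted benzoyl donor onto it; the closest known reaction types are the dioxinone-thermolysis/acylketene-trapping/aldol-aromatisation synthesis of alkyl resorcylates and the acetoacetylation of phenols by dioxinone-derived acylketenes.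

Step 6
Reactants: 14 benzyl 4-(benzyloxy)-5-[(2,4-dihydroxy-6-methylbenzoyl)oxy]-2-hydroxy-6-methylbenzoate
Product: 15 benzyl 4-(benzyloxy)-2-hydroxy-5-[(2-hydroxy-4-methoxy-6-methylbenzoyl)oxy]-6-methylbenzoate
Conditions: MeI (1.1 equiv), K2CO3 (1.1 equiv), acetone, rt
Reagents that add atoms: iodomethane CI
Why: Williamson O-methylation of the only phenol not hydrogen-bonded to an ortho carbonyl (ring A 4-OH), the same selectivity that turns orsellinates into everninates.

Step 7
Reactants: 15 benzyl 4-(benzyloxy)-2-hydroxy-5-[(2-hydroxy-4-methoxy-6-methylbenzoyl)oxy]-6-methylbenzoate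
Product: 17 benzyl 4-(benzyloxy)-3-formyl-5-[(3-formyl-2-hydroxy-4-methoxy-6-methylbenzoyl)oxy]-2-hydroxy-6-methylbenzoate, via bis(chloromethoxymethyl) adduct 16 (not isolated)
Conditions: TiCl4 (8 equiv), Cl2CHOMe (6 equiv), CH2Cl2, −20 → 0 °C; then ice-cold 1 M HCl
Reagents that add atoms: dichloromethyl methyl ether COC(Cl)Cl; water O
Why: Twofold Rieche formylation in which each titanium phenoxide delivers the electrophile to its ortho carbon: C3 of ring A (between OH and OMe) and the only free position of ring B. The α-chloro ethers are hydrolysed to the aldehydes on work-up.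

Step 8
Reactants: 17 benzyl 4-(benzyloxy)-3-formyl-5-[(3-formyl-2-hydroxy-4-methoxy-6-methylbenzoyl)oxy]-2-hydroxy-6-methylbenzoate
Product: 18 3-formyl-5-[(3-formyl-2-hydroxy-4-methoxy-6-methylbenzoyl)oxy]-2,4-dihydroxy-6-methylbenzoic acid
Conditions: H2 (1 atm), 10% Pd/C, EtOAc, rt, 1–2 h (TLC control)
Reagents that add atoms: none
Why: Catalytic hydrogenolysis removes the benzyl ester and the benzyl ether together, while the two aldehydes, each chelated to an ortho hydroxyl, and the hindered depside ester survive the short exposure.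

## Compound list

1 | 2,2,6-trimethyl-4H-1,3-dioxin-4-one | CC1=CC(=O)OC(C)(C)O1 | starting material
2 | acetyl chloride | CC(Cl)=O | starting material
3 | lithium dienolate of 1 (lithium 2,2-dimethyl-6-methylidene-1,3-dioxin-4-olate; not isolated) | [Li+].[O-]C1=CC(=C)OC(C)(C)O1 | intermediate
4 | 2,2-dimethyl-6-(2-oxopropyl)-4H-1,3-dioxin-4-one | CC(=O)CC1=CC(=O)OC(C)(C)O1 | intermediate
5 | N-methoxy-N-methylacetamide | CON(C)C(C)=O | starting material
6 | dilithium dianion of 4 (not isolated) | [Li+].[Li+].C=C([O-])C=C1C=C([O-])OC(C)(C)O1 | intermediate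
7 | 6-(2,4-dioxopentyl)-2,2-dimethyl-4H-1,3-dioxin-4-one | CC(=O)CC(=O)CC1=CC(=O)OC(C)(C)O1 | intermediate
8 | orsellinic acid (2,4-dihydroxy-6-methylbenzoic acid) | Cc1cc(O)cc(O)c1C(=O)O | starting material
9 | benzyl 4-(benzyloxy)-2-hydroxy-6-methylbenzoate | Cc1cc(OCc2ccccc2)cc(O)c1C(=O)OCc1ccccc1 | intermediate
10 | benzyl 4-(benzyloxy)-2-methyl-3,6-dioxocyclohexa-1,4-diene-1-carboxylate (quinone; not isolated) | CC1=C(C(=O)OCc2ccccc2)C(=O)C=C(OCc2ccccc2)C1=O | intermediate
11 | benzyl 4-(benzyloxy)-2,5-dihydroxy-6-methylbenzoate | Cc1c(O)c(OCc2ccccc2)cc(O)c1C(=O)OCc1ccccc1 | intermediate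
12 | acylketene 3,5,7-trioxooct-1-en-1-one (not isolated) | CC(=O)CC(=O)CC(=O)C=C=O | intermediate
13 | benzyl 4-(benzyloxy)-2-hydroxy-6-methyl-5-[(3,5,7-trioxooctanoyl)oxy]benzoate (not isolated) | Cc1c(OC(=O)CC(=O)CC(=O)CC(C)=O)c(OCc2ccccc2)cc(O)c1C(=O)OCc1ccccc1 | intermediate
14 | benzyl 4-(benzyloxy)-5-[(2,4-dihydroxy-6-methylbenzoyl)oxy]-2-hydroxy-6-methylbenzoate | Cc1cc(O)cc(O)c1C(=O)Oc1c(C)c(C(=O)OCc2ccccc2)c(O)cc1OCc1ccccc1 | intermediate
15 | benzyl 4-(benzyloxy)-2-hydroxy-5-[(2-hydroxy-4-methoxy-6-methylbenzoyl)oxy]-6-methylbenzoate | Cc1cc(OC)cc(O)c1C(=O)Oc1c(C)c(C(=O)OCc2ccccc2)c(O)cc1OCc1ccccc1 | intermediate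
16 | benzyl 4-(benzyloxy)-3-[chloro(methoxy)methyl]-5-({3-[chloro(methoxy)methyl]-2-hydroxy-4-methoxy-6-methylbenzoyl}oxy)-2-hydroxy-6-methylbenzoate (transient, configuration at the two CHCl centres undefined; not isolated) | COC(Cl)c1c(OC)cc(C)c(C(=O)Oc2c(C)c(C(=O)OCc3ccccc3)c(O)c(C(Cl)OC)c2OCc2ccccc2)c1O | intermediate
17 | benzyl 4-(benzyloxy)-3-formyl-5-[(3-formyl-2-hydroxy-4-methoxy-6-methylbenzoyl)oxy]-2-hydroxy-6-methylbenzoate | COc1cc(C)c(C(=O)Oc2c(C)c(C(=O)OCc3ccccc3)c(O)c(C=O)c2OCc2ccccc2)c(O)c1C=O | intermediate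
18 | 3-formyl-5-[(3-formyl-2-hydroxy-4-methoxy-6-methylbenzoyl)oxy]-2,4-dihydroxy-6-methylbenzoic acid | COc1cc(C)c(C(=O)Oc2c(C)c(C(=O)O)c(O)c(C=O)c2O)c(O)c1C=O | target

## Step count and risks

Total step count: 8. Longest linear sequence: 6 steps (1 → 4 → 7 → 14 → 15 → 17 → 18, steps 1, 2, 5, 6, 7, 8). The ring-B branch 8 → 9 → 11 (steps 3, 4) joins at step 5 and is equally long to the target.

The three steps most likely to fail:

**Step 5 (key step).** The aryl ester in 13 is a better leaving group than an alkyl ester, so Claisen-type closure with loss of the aryloxide could compete with the aldol. Ketene dimerisation could also outrun the hindered phenol. The fallback makes ring A first and transfers it photochemically. It sets out from 7, which on its own with Et3N then TFA (no thermolysis) aromatises to 7-hydroxy-2,2,5-trimethyl-4H-1,3-benzodioxin-4-one F1. MeI/K2CO3 in acetone gives 7-methoxy-2,2,5-trimethyl-4H-1,3-benzodioxin-4-one F2. Irradiation of F2 (300 nm, CH2Cl2) in the presence of 11 expels acetone to give the quinoketene 3-methoxy-5-methyl-6-(oxomethylidene)cyclohexa-2,4-dien-1-one F3 (not isolated). The 5-OH of 11 traps it, and the fallback comes back to the route at 15, so step 6 is skipped.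

**Step 7.** Formylation of ring A at C5 instead of C3, incomplete second formylation, or TiCl4 attack on the benzyl groups are the concerns. Partial loss of the ether benzyl group alone would be tolerable, because step 8 removes it anyway. The fallback sets out from 15 and replaces Lewis-acid Friedel–Crafts formylation with magnesium-phenoxide-directed ortho-hydroxymethylation/redox (MgCl2, Et3N, paraformaldehyde, MeCN, 80 °C). Each magnesium phenoxide can deliver formaldehyde only to its own ortho carbon. This gives benzyl 4-(benzyloxy)-2-hydroxy-3-(hydroxymethyl)-5-{[2-hydroxy-3-(hydroxymethyl)-4-methoxy-6-methylbenzoyl]oxy}-6-methylbenzoate F4 as its magnesium alkoxide (not isolated). Hydride transfer to further formaldehyde oxidises it in the flask, and the fallback comes back at 17.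

**Step 4.** The chelated, ester-bearing phenol may be sluggish toward the iodine(III) oxidant, or water may attack ortho. The fallback sets out from 9 and uses Elbs persulfate oxidation (K2S2O8, aq NaOH/pyridine, 0 °C → rt), a direct para-hydroxylation that avoids the quinone. It gives potassium 6-(benzyloxy)-3-[(benzyloxy)carbonyl]-4-hydroxy-2-methylphenyl sulfate F5, which is hydrolysed (dilute HCl, THF, 60 °C) and comes back at 11.

## Further compounds

F1 | step 5 | 7-hydroxy-2,2,5-trimethyl-4H-1,3-benzodioxin-4-one | Cc1cc(O)cc2OC(C)(C)OC(=O)c12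
F2 | step 5 | 7-methoxy-2,2,5-trimethyl-4H-1,3-benzodioxin-4-one | COc1cc(C)c2C(=O)OC(C)(C)Oc2c1
F3 | step 5 | 3-methoxy-5-methyl-6-(oxomethylidene)cyclohexa-2,4-dien-1-one (quinoketene, not isolated) | COC1=CC(=O)C(=C=O)C(C)=C1
F4 | step 7 | benzyl 4-(benzyloxy)-2-hydroxy-3-(hydroxymethyl)-5-{[2-hydroxy-3-(hydroxymethyl)-4-methoxy-6-methylbenzoyl]oxy}-6-methylbenzoate (not isolated) | COc1cc(C)c(C(=O)Oc2c(C)c(C(=O)OCc3ccccc3)c(O)c(CO)c2OCc2ccccc2)c(O)c1CO
F5 | step 4 | potassium 6-(benzyloxy)-3-[(benzyloxy)carbonyl]-4-hydroxy-2-methylphenyl sulfate | Cc1c(OS(=O)(=O)[O-])c(OCc2ccccc2)cc(O)c1C(=O)OCc1ccccc1.[K+]
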